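**Retrosynthetic overview**
1. Target 13 ⇒ two Friedel–Crafts C-benzylations with 4-hydroxybenzyl alcohol at the two ring positions of 3-methoxy-5-(2-phenylethyl)phenol 9 that lie para to an oxygen.
2. 9 ⇒ key C–O disconnection: the aryl–OMe bond is made from methanol and 5-styrylcyclohexane-1,3-dione 6, and the ring aromatises by passing its two surplus hydrogens to the styryl C=C.
3. 6 ⇒ Michael addition / Claisen ring closure / decarboxylation from cinnamylideneacetone 1 and dimethyl malonate 2.
4. Ring order: the central ring is built alicyclic (step 1) and aromatised as the C–OMe bond forms (step 2); the two phenol arms go on last (step 3); the other three rings are bought.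

Assumption: the target has no stereocentre (it is achiral), so there is no enantiomer to control; the SMILES is taken as drawn.

**Step 1**
Reactants: 1 (3E,5E)-6-phenylhexa-3,5-dien-2-one; 2 dimethyl propanedioate (dimethyl malonate)
Product: 6 5-[(E)-2-phenylethenyl]cyclohexane-1,3-dione, via Michael adduct 3 (not isolated), via cyclic keto ester 4 (not isolated), via keto acid 5 (not isolated)
Conditions: NaOMe (1.1 equiv), MeOH, reflux; then aq. NaOH, reflux; then HCl (pH 1), 90 °C
Reagents that add atoms: none
Why: Classical dihydroresorcinol synthesis: the malonate anion adds 1,4 to the dienone (Michael addition), the methyl-ketone enolate closes the six-membered ring on one ester (intramolecular Claisen condensation), and saponification followed by decarboxylation of the β-keto acid gives 6, which has no stereocentre and keeps the E alkene.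

**Step 2**
Reactants: 6 5-[(E)-2-phenylethenyl]cyclohexane-1,3-dione; 7 methanol
Product: 9 3-methoxy-5-(2-phenylethyl)phenol, via vinylogous ester 8 (not isolated)
Conditions: MeOH (20 equiv), TsOH·H2O (5 mol %), PhMe, 70 °C; then 10% Pd/C (5 mol % Pd), sealed tube, 150 °C
Reagents that add atoms: methanol (compound 7), CO
Why: Proposed new method: acid-catalysed condensation of the vinylogous acid with methanol forms the ring C–OMe bond (enol ether 8), and Pd–H chain-walking (or surface dehydrogenation/re-hydrogenation) then moves the two surplus ring hydrogens onto the styryl C=C, so the ring aromatises to the mono-methyl ether with no external oxidant or reductant and the saturated bibenzyl bridge appears in the same operation; the closest known reaction types are the iodine–methanol methoxy-aromatisation of cyclohexane-1,3-diones and the Pd/C isoaromatisation of carvone to carvacrol, and no stereocentre remains in 9.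

**Step 3**
Reactants: 9 3-methoxy-5-(2-phenylethyl)phenol; 10 4-(hydroxymethyl)phenol (4-hydroxybenzyl alcohol, 2.2 equiv)
Product: 13 2,4-bis[(4-hydroxyphenyl)methyl]-5-methoxy-3-(2-phenylethyl)phenol, via para-monobenzyl phenol 11 (not isolated), via ortho-monobenzyl phenol 12 (not isolated)
Conditions: 10 added slowly, TsOH·H2O (5 mol %), HFIP, 40 °C
Reagents that add atoms: none
Why: Two-fold Friedel–Crafts benzylation through the p-quinone methide / 4-hydroxybenzyl cation released from 10; this soft electrophile should attack the two positions para to an oxygen (C4 para to OH, C2 para to OMe, both flanking the phenethyl chain) in preference to C6 between the oxygens, which has only ortho activation, and the dioxygenated ring of 9 is far more nucleophilic than the mono-oxygenated rings of 10 and of the product, which limits self-condensation; no stereocentre is formed.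

**Compound list**
1 | (3E,5E)-6-phenylhexa-3,5-dien-2-one (cinnamylideneacetone) | CC(=O)/C=C/C=C/c1ccccc1 | starting material
2 | dimethyl propanedioate (dimethyl malonate) | COC(=O)CC(=O)OC | starting material
3 | dimethyl 2-[(1E)-5-oxo-1-phenylhex-1-en-3-yl]propanedioate (racemic) | COC(=O)C(C(=O)OC)C(CC(C)=O)/C=C/c1ccccc1 | intermediate
4 | methyl 2,4-dioxo-6-[(E)-2-phenylethenyl]cyclohexane-1-carboxylate (racemic, formed as its sodium enolate) | COC(=O)C1C(=O)CC(=O)CC1/C=C/c1ccccc1 | intermediate
5 | 2,4-dioxo-6-[(E)-2-phenylethenyl]cyclohexane-1-carboxylic acid (racemic) | OC(=O)C1C(=O)CC(=O)CC1/C=C/c1ccccc1 | intermediate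
6 | 5-[(E)-2-phenylethenyl]cyclohexane-1,3-dione | O=C1CC(=O)CC(/C=C/c2ccccc2)C1 | intermediate
7 | methanol | CO | starting material
8 | 3-methoxy-5-[(E)-2-phenylethenyl]cyclohex-2-en-1-one (racemic) | COC1=CC(=O)CC(/C=C/c2ccccc2)C1 | intermediate
9 | 3-methoxy-5-(2-phenylethyl)phenol | COc1cc(O)cc(CCc2ccccc2)c1 | intermediate
10 | 4-(hydroxymethyl)phenol (4-hydroxybenzyl alcohol) | OCc1ccc(O)cc1 | starting material
11 | 4-[(4-hydroxyphenyl)methyl]-3-methoxy-5-(2-phenylethyl)phenol | COc1cc(O)cc(CCc2ccccc2)c1Cc1ccc(O)cc1 | intermediate
12 | 2-[(4-hydroxyphenyl)methyl]-5-methoxy-3-(2-phenylethyl)phenol | COc1cc(O)c(Cc2ccc(O)cc2)c(CCc2ccccc2)c1 | intermediate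
13 | 2,4-bis[(4-hydroxyphenyl)methyl]-5-methoxy-3-(2-phenylethyl)phenol | COc1cc(O)c(Cc2ccc(O)cc2)c(CCc2ccccc2)c1Cc1ccc(O)cc1 | target

**Total step count:** 3. **Longest linear sequence:** 3.

**Steps most likely to fail, with fallbacks**

Step 2 (the proposed new step). The palladium stage may stall, disproportionate, or aromatise 6 before the enol ether has formed, which would give the free resorcinol. The fallback uses known chemistry and sets out from 6: hydrogenation of the side-chain alkene (H2, Pd/C, EtOAc, rt) gives 5-(2-phenylethyl)cyclohexane-1,3-dione F2, and the iodine–methanol oxidative aromatisation (I2, MeOH, reflux) then gives the resorcinol mono-methyl ether, which comes back to the route at 9.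

Step 3. The risks are attack at the position between the two oxygens, a third benzylation, and oligomerisation of 10. The fallback gives up electrophilic benzylation for halogenation and cross-coupling and sets out from 9: O-methylation (Me2SO4, K2CO3, acetone) gives 1,3-dimethoxy-5-(2-phenylethyl)benzene F3; NBS (2.05 equiv, MeCN) brominates para to each methoxy group to give 2,4-dibromo-1,5-dimethoxy-3-(2-phenylethyl)benzene F4; two-fold Negishi coupling with (4-methoxybenzyl)zinc chloride (Pd(OAc)2/SPhos, THF, 60 °C) gives 1,5-dimethoxy-2,4-bis[(4-methoxyphenyl)methyl]-3-(2-phenylethyl)benzene F5; excess NaSEt in DMF at 150 °C then cleaves both arm ethers and only one of the two central ethers, because the first phenoxide deactivates its own ring, and the route is rejoined at 13.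

Step 1. Under hot methoxide the dienone 1 can polymerise or take up malonate in the 1,6-sense. The fallback reverses the order of C–C bond formation and sets out from 2: Knoevenagel condensation with cinnamaldehyde (piperidine/AcOH, PhMe, Dean–Stark) gives dimethyl 2-[(2E)-3-phenylprop-2-en-1-ylidene]propanedioate F1; 1,4-addition of the lithium enolate of acetone (LDA, THF, −78 °C) then gives the Michael adduct, which comes back to the route at 3 and is cyclised, saponified and decarboxylated as in step 1.

**Further compounds**
F1 | step 1 | dimethyl 2-[(2E)-3-phenylprop-2-en-1-ylidene]propanedioate | COC(=O)C(=C/C=C/c1ccccc1)C(=O)OC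
F2 | step 2 | 5-(2-phenylethyl)cyclohexane-1,3-dione | O=C1CC(=O)CC(CCc2ccccc2)C1
F3 | step 3 | 1,3-dimethoxy-5-(2-phenylethyl)benzene | COc1cc(OC)cc(CCc2ccccc2)c1
F4 | step 3 | 2,4-dibromo-1,5-dimethoxy-3-(2-phenylethyl)benzene | COc1cc(OC)c(Br)c(CCc2ccccc2)c1Br
F5 | step 3 | 1,5-dimethoxy-2,4-bis[(4-methoxyphenyl)methyl]-3-(2-phenylethyl)benzene | COc1ccc(Cc2c(OC)cc(OC)c(Cc3ccc(OC)cc3)c2CCc2ccccc2)cc1
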